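**Retrosynthetic overview**
1. Target ⇐ acetal hydrolysis/desilylation ⇐ ten-membered ring closed last by ring-closing metathesis at C1=C10.
2. Metathesis diene ⇐ C9 aldehyde + 2-bromoacrolein acetal (Nozaki–Hiyama–Kishi, C9–C10); the aldehyde comes from glycol cleavage of a glyceraldehyde-derived dioxolane.
3. α-Methylene lactone ⇐ 2,3-dihydrofuran enol ether (oxidation, then methylenation); C8 ester ⇐ Mitsunobu inversion.
4. trans-2,3-Disubstituted dihydrofuran ⇐ anti opening of an oxetane acetal at C6 by an alkenylcopper made by carbocupration (C3–C4 and C5–C6).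
5. Oxetane acetal ⇐ furan + D-glyceraldehyde acetonide by Paternò–Büchi photocycloaddition; furan supplies O, C6, C7, C11 and C12 of the lactone. Ring order: oxetane/dihydrofuran bicycle → lactone → ten-membered ring.

Assumption: atom labels C1–C15 follow germacrane numbering of the target; TIPS = tri(propan-2-yl)silyl; compounds 2, 4, 5, 9, 12 and 19 are bought.

**Step 1**
Reactants: 1 furan; 2 (4R)-2,2-dimethyl-1,3-dioxolane-4-carbaldehyde
Product: 3 (1S,5R,6S)-6-[(4R)-2,2-dimethyl-1,3-dioxolan-4-yl]-2,7-dioxabicyclo[3.2.0]hept-3-ene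
Conditions: hν (medium-pressure mercury lamp, Vycor filter), furan (20 equiv, solvent), −20 °C; chromatography on Et3N-deactivated silica
Reagents that add atoms: none
Why: The Paternò–Büchi [2+2] photocycloaddition of an aldehyde to furan is regioselective (carbonyl O to the furan α-carbon) and exo-selective, so it dearomatises furan and sets C6, C7 and C8 relative to each other, while the dioxolane centre (excised later) gives little facial bias, so 3 is separated from its exo diastereomer (about 1:1 expected).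

**Step 2**
Reactants: 3 photoadduct; 4 but-3-en-1-ylmagnesium bromide; 5 tri(propan-2-yl)(prop-2-yn-1-yloxy)silane
Product: 8 (S)-[(4R)-2,2-dimethyl-1,3-dioxolan-4-yl]{(2R,3R)-2-[(1E)-2-(TIPSOCH2)hexa-1,5-dien-1-yl]-2,3-dihydrofuran-3-yl}methanol, via but-3-enylcopper 6 (not isolated), via alkenylcopper 7 (not isolated)
Conditions: 4, CuBr·SMe2 (1 equiv), Et2O/Me2S, −45 °C; 5, −25 °C, 2 h; then BF3·OEt2, 3 (0.5 equiv), −78 → −40 °C; H2O
Reagents that add atoms: none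
Why: Proposed new method: Normant syn-carbocupration of the propargyl silyl ether gives alkenylcopper 7 with copper cis to the butenyl chain, and its BF3 complex should open the strained 2-alkoxyoxetane acetal of 3 at C6 anti to the departing oxetane oxygen (closest known type: RCu·BF3 cleavage of cyclic acetals and oxetanes with inversion), which gives the 2,3-trans dihydrofuran, frees the C8 hydroxyl and transfers the C4=C5 geometry with retention.

**Step 3**
Reactants: 8 alcohol; 9 (2R)-2-methylbutanoic acid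
Product: 10 (R)-[(4R)-2,2-dimethyl-1,3-dioxolan-4-yl]{(2R,3S)-2-[(1E)-2-(TIPSOCH2)hexa-1,5-dien-1-yl]-2,3-dihydrofuran-3-yl}methyl (2R)-2-methylbutanoate
Conditions: PPh3, DIAD, toluene, 0 °C → rt
Reagents that add atoms: none
Why: Mitsunobu esterification displaces the oxyphosphonium by the carboxylate in an SN2 step, so the C8 carbinol (anti to C7 after the exo photocycloaddition) is inverted to the syn relationship of the target while the ester is installed.

**Step 4**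
Reactants: 10 ester
Product: 11 (R)-[(4R)-2,2-dimethyl-1,3-dioxolan-4-yl]{(2R,3S)-5-oxo-2-[(1E)-2-(TIPSOCH2)hexa-1,5-dien-1-yl]oxolan-3-yl}methyl (2R)-2-methylbutanoate
Conditions: pyridinium chlorochromate (C5H5NH)[CrO3Cl], NaOAc, 4 Å molecular sieves, CH2Cl2, rt
Reagents that add atoms: pyridinium chlorochromate, [O-][Cr](=O)(=O)Cl.c1cc[nH+]cc1
Why: Chlorochromate oxidation of a cyclic enol ether to the lactone (known for 2,3-dihydrofurans) places the C12 carbonyl without touching the isolated alkenes, silyl ether or acetonide, and no stereocentre is involved.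

**Step 5**
Reactants: 11 lactone; 12 N,N-dimethylmethyleneiminium iodide
Product: 16 (R)-[(4R)-2,2-dimethyl-1,3-dioxolan-4-yl]{(2R,3S)-4-methylidene-5-oxo-2-[(1E)-2-(TIPSOCH2)hexa-1,5-dien-1-yl]oxolan-3-yl}methyl (2R)-2-methylbutanoate, via lithium enolate 13 (not isolated), via Mannich base 14 (not isolated), via ammonium iodide 15 (not isolated)
Conditions: LiN(SiMe3)2 (1.05 equiv), THF, −78 °C; 12, −78 °C → rt; MeI, THF, rt; sat. aq. NaHCO3, rt
Reagents that add atoms: none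
Why: The lactone CH2 is the most acidic and least hindered α-position, so kinetic enolisation, Mannich reaction, N-methylation and loss of trimethylamine (Eschenmoser α-methylenation) give the methylene lactone, and the transient C11 centre is destroyed again.

**Step 6**
Reactants: 16 methylene lactone
Product: 18 (1R)-1-{(2R,3S)-4-methylidene-5-oxo-2-[(1E)-2-(TIPSOCH2)hexa-1,5-dien-1-yl]oxolan-3-yl}-2-oxoethyl (2R)-2-methylbutanoate, via diol 17 (not isolated)
Conditions: H5IO6 (1.5 equiv), EtOAc, rt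
Reagents that add atoms: none
Why: Periodic acid removes the terminal acetonide and cleaves the resulting 1,2-diol in one pot (glycol cleavage), which unveils the C9 aldehyde without base so that the adjacent C8 acyloxy centre is not epimerised.

**Step 7**
Reactants: 18 aldehyde; 19 2-bromo-3,3-diethoxyprop-1-ene
Product: 21 (1R,2S)-3-(diethoxymethyl)-2-hydroxy-1-{(2R,3S)-4-methylidene-5-oxo-2-[(1E)-2-(TIPSOCH2)hexa-1,5-dien-1-yl]oxolan-3-yl}but-3-en-1-yl (2R)-2-methylbutanoate, via alkenylchromium 20 (not isolated)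
Conditions: CrCl2 (6 equiv), NiCl2 (2 mol %), DMSO/THF, rt; H2O
Reagents that add atoms: none
Why: The Nozaki–Hiyama–Kishi reaction adds the alkenylchromium reagent only to the aldehyde in the presence of lactone, ester and enoate, and Felkin–Anh attack anti to the C8 acyloxy group gives the 8,9-anti (erythro) carbinol at C9.

**Step 8**
Reactants: 21 diene
Product: 22 (3aS,4R,5S,6E,10E,11aR)-6-(diethoxymethyl)-5-hydroxy-3-methylidene-2-oxo-10-(TIPSOCH2)-2,3,3a,4,5,8,9,11a-octahydrocyclodeca[b]furan-4-yl (2R)-2-methylbutanoate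
Conditions: second-generation Hoveyda–Grubbs catalyst RuCl2(H2IMes)(=CH–C6H4–2-OiPr) (15 mol %), toluene (0.5 mM), 80 °C, argon sparge
Reagents that add atoms: none
Why: Ring-closing metathesis between the terminal vinyl group and the methylene of the 2-substituted allylic alcohol closes the ten-membered ring with loss of ethene, and the ring size together with the trans lactone and the cis C4=C5 bond enforces the ring-cis geometry at C1=C10 (CIP E).

**Step 9**
Reactants: 22 macrocyclic acetal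
Product: 24 (3aS,4R,5S,6E,10E,11aR)-6-formyl-5-hydroxy-10-(hydroxymethyl)-3-methylidene-2-oxo-2,3,3a,4,5,8,9,11a-octahydrocyclodeca[b]furan-4-yl (2R)-2-methylbutanoate, via silyl ether aldehyde 23 (not isolated)
Conditions: 48% aq. HF, MeCN, 0 °C → rt
Reagents that add atoms: water, O
Why: Aqueous HF hydrolyses the diethyl acetal to the conjugated aldehyde and cleaves the primary silyl ether (acetal hydrolysis and desilylation), conditions under which the methylene lactone, the ester and the four ring stereocentres are stable.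

**Compound list**
1 | furan | c1ccoc1 | starting material
2 | (4R)-2,2-dimethyl-1,3-dioxolane-4-carbaldehyde | O=C[C@H]1COC(C)(C)O1 | starting material
3 | (1S,5R,6S)-6-[(4R)-2,2-dimethyl-1,3-dioxolan-4-yl]-2,7-dioxabicyclo[3.2.0]hept-3-ene | C1=C[C@H]2[C@@H](O1)O[C@@H]2[C@H]3COC(C)(C)O3 | intermediate
4 | but-3-en-1-ylmagnesium bromide | C=CCC[Mg]Br | starting material
5 | tri(propan-2-yl)(prop-2-yn-1-yloxy)silane | C#CCO[Si](C(C)C)(C(C)C)C(C)C | starting material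
6 | but-3-en-1-ylcopper | C=CCC[Cu] | intermediate
7 | (E)-[2-(TIPSOCH2)hexa-1,5-dien-1-yl]copper | [Cu]/C=C(/CO[Si](C(C)C)(C(C)C)C(C)C)CCC=C | intermediate
8 | (S)-[(4R)-2,2-dimethyl-1,3-dioxolan-4-yl]{(2R,3R)-2-[(1E)-2-(TIPSOCH2)hexa-1,5-dien-1-yl]-2,3-dihydrofuran-3-yl}methanol | C1=C[C@@H]([C@H](O1)/C=C(/CO[Si](C(C)C)(C(C)C)C(C)C)CCC=C)[C@H](O)[C@H]2COC(C)(C)O2 | intermediate
9 | (2R)-2-methylbutanoic acid | CC[C@@H](C)C(=O)O | starting material
10 | (R)-[(4R)-2,2-dimethyl-1,3-dioxolan-4-yl]{(2R,3S)-2-[(1E)-2-(TIPSOCH2)hexa-1,5-dien-1-yl]-2,3-dihydrofuran-3-yl}methyl (2R)-2-methylbutanoate | C1=C[C@@H]([C@H](O1)/C=C(/CO[Si](C(C)C)(C(C)C)C(C)C)CCC=C)[C@@H](OC(=O)[C@H](C)CC)[C@H]2COC(C)(C)O2 | intermediate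
11 | (R)-[(4R)-2,2-dimethyl-1,3-dioxolan-4-yl]{(2R,3S)-5-oxo-2-[(1E)-2-(TIPSOCH2)hexa-1,5-dien-1-yl]oxolan-3-yl}methyl (2R)-2-methylbutanoate | O=C1C[C@@H]([C@H](O1)/C=C(/CO[Si](C(C)C)(C(C)C)C(C)C)CCC=C)[C@@H](OC(=O)[C@H](C)CC)[C@H]2COC(C)(C)O2 | intermediate
12 | N,N-dimethylmethyleneiminium iodide (Eschenmoser's salt) | C=[N+](C)C.[I-] | starting material
13 | lithium enolate of 11 | [Li+].[O-]C1=C[C@@H]([C@H](O1)/C=C(/CO[Si](C(C)C)(C(C)C)C(C)C)CCC=C)[C@@H](OC(=O)[C@H](C)CC)[C@H]2COC(C)(C)O2 | intermediate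
14 | 4-[(dimethylamino)methyl] derivative of 11 (both C4 epimers of the oxolanone) | CN(C)CC1C(=O)O[C@H](/C=C(/CO[Si](C(C)C)(C(C)C)C(C)C)CCC=C)[C@H]1[C@@H](OC(=O)[C@H](C)CC)[C@H]2COC(C)(C)O2 | intermediate
15 | trimethylammonium iodide derived from 14 | C[N+](C)(C)CC1C(=O)O[C@H](/C=C(/CO[Si](C(C)C)(C(C)C)C(C)C)CCC=C)[C@H]1[C@@H](OC(=O)[C@H](C)CC)[C@H]2COC(C)(C)O2.[I-] | intermediate
16 | (R)-[(4R)-2,2-dimethyl-1,3-dioxolan-4-yl]{(2R,3S)-4-methylidene-5-oxo-2-[(1E)-2-(TIPSOCH2)hexa-1,5-dien-1-yl]oxolan-3-yl}methyl (2R)-2-methylbutanoate | C=C1C(=O)O[C@H](/C=C(/CO[Si](C(C)C)(C(C)C)C(C)C)CCC=C)[C@H]1[C@@H](OC(=O)[C@H](C)CC)[C@H]2COC(C)(C)O2 | intermediate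
17 | (1R,2R)-2,3-dihydroxy-1-{(2R,3S)-4-methylidene-5-oxo-2-[(1E)-2-(TIPSOCH2)hexa-1,5-dien-1-yl]oxolan-3-yl}propyl (2R)-2-methylbutanoate | C=C1C(=O)O[C@H](/C=C(/CO[Si](C(C)C)(C(C)C)C(C)C)CCC=C)[C@H]1[C@@H](OC(=O)[C@H](C)CC)[C@H](O)CO | intermediate
18 | (1R)-1-{(2R,3S)-4-methylidene-5-oxo-2-[(1E)-2-(TIPSOCH2)hexa-1,5-dien-1-yl]oxolan-3-yl}-2-oxoethyl (2R)-2-methylbutanoate | C=C1C(=O)O[C@H](/C=C(/CO[Si](C(C)C)(C(C)C)C(C)C)CCC=C)[C@H]1[C@@H](OC(=O)[C@H](C)CC)C=O | intermediate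
19 | 2-bromo-3,3-diethoxyprop-1-ene | C=C(Br)C(OCC)OCC | starting material
20 | dichloro(3,3-diethoxyprop-1-en-2-yl)chromium | C=C([Cr](Cl)Cl)C(OCC)OCC | intermediate
21 | (1R,2S)-3-(diethoxymethyl)-2-hydroxy-1-{(2R,3S)-4-methylidene-5-oxo-2-[(1E)-2-(TIPSOCH2)hexa-1,5-dien-1-yl]oxolan-3-yl}but-3-en-1-yl (2R)-2-methylbutanoate | C=C1C(=O)O[C@H](/C=C(/CO[Si](C(C)C)(C(C)C)C(C)C)CCC=C)[C@H]1[C@@H](OC(=O)[C@H](C)CC)[C@@H](O)C(=C)C(OCC)OCC | intermediate
22 | (3aS,4R,5S,6E,10E,11aR)-6-(diethoxymethyl)-5-hydroxy-3-methylidene-2-oxo-10-(TIPSOCH2)-2,3,3a,4,5,8,9,11a-octahydrocyclodeca[b]furan-4-yl (2R)-2-methylbutanoate | C=C1C(=O)O[C@@H]2/C=C(/CO[Si](C(C)C)(C(C)C)C(C)C)CC/C=C(/C(OCC)OCC)[C@H](O)[C@H](OC(=O)[C@H](C)CC)[C@@H]12 | intermediate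
23 | (3aS,4R,5S,6E,10E,11aR)-6-formyl-5-hydroxy-3-methylidene-2-oxo-10-(TIPSOCH2)-2,3,3a,4,5,8,9,11a-octahydrocyclodeca[b]furan-4-yl (2R)-2-methylbutanoate | C=C1C(=O)O[C@@H]2/C=C(/CO[Si](C(C)C)(C(C)C)C(C)C)CC/C=C(/C=O)[C@H](O)[C@H](OC(=O)[C@H](C)CC)[C@@H]12 | intermediate
24 | (3aS,4R,5S,6E,10E,11aR)-6-formyl-5-hydroxy-10-(hydroxymethyl)-3-methylidene-2-oxo-2,3,3a,4,5,8,9,11a-octahydrocyclodeca[b]furan-4-yl (2R)-2-methylbutanoate | C=C1C(=O)O[C@@H]2/C=C(/CO)CC/C=C(/C=O)[C@H](O)[C@H](OC(=O)[C@H](C)CC)[C@@H]12 | target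

**Totals**
Total step count: 9. Longest linear sequence: 9 steps (1 → 24); all other building blocks are bought and used directly.

**Steps most likely to fail, with fallbacks**

Step 2. BF3 may ionise 3 to a cation that loses H7 and aromatises to a 3-furyl carbinol faster than the alkenylcopper forms the C5–C6 bond. The fallback sets out from 3 and removes that pathway by oxidising first: buffered pyridinium chlorochromate (C5H5NH)[CrO3Cl] converts the enol ether of 3 into the bicyclic acylal lactone F1, which cannot aromatise. Alkenylcopper 7 with BF3·OEt2 then opens the acylal carbon anti to the oxetane oxygen to give the trans hydroxy lactone F2. Mitsunobu esterification of F2 with 9 (PPh3, DIAD) comes back to the route at 11.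

Step 3. The C8 carbinol lies between two branched carbons, so the Mitsunobu displacement may stall or eliminate. The fallback sets out from 8 and inverts C8 by oxidation and reduction instead: Dess–Martin periodinane gives the ketone F3, and LiBH(s-Bu)3 at −78 °C reduces it under Felkin–Anh control (hydride anti to the dioxolane C–O bond) to the epimeric alcohol F4. Acylation of F4 with 9 (DCC, DMAP) comes back to the route at 10.

Step 8. Metathesis onto the hindered 1,1-disubstituted alkene to close a ten-membered ring may give oligomers instead. The fallback sets out from 16 and closes the ring at C9–C10 by chromium-mediated addition instead: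
- Cross-metathesis of 16 with acrolein (same ruthenium catalyst) gives the (E)-enal F5.
- Iodine (I2) and pyridine give the (Z)-2-iodo enal F6.
- HC(OEt)3 with pyridinium tosylate gives the iodo diethyl acetal F7.
- H5IO6 cleaves the acetonide through the diol F8 to the iodo aldehyde F9.
- CrCl2 with catalytic NiCl2 in DMSO at high dilution forms the alkenylchromium species F10, which adds to the C9 aldehyde intramolecularly with retention of alkene geometry and comes back to the route at 22.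

**Further compounds**
F1 | step 2 | (1R,5R,6S)-6-[(4R)-2,2-dimethyl-1,3-dioxolan-4-yl]-2,7-dioxabicyclo[3.2.0]heptan-3-one | O=C1C[C@H]2[C@@H](O1)O[C@@H]2[C@H]3COC(C)(C)O3
F2 | step 2 | (S)-[(4R)-2,2-dimethyl-1,3-dioxolan-4-yl]{(2R,3R)-5-oxo-2-[(1E)-2-(TIPSOCH2)hexa-1,5-dien-1-yl]oxolan-3-yl}methanol | O=C1C[C@@H]([C@H](O1)/C=C(/CO[Si](C(C)C)(C(C)C)C(C)C)CCC=C)[C@H](O)[C@H]2COC(C)(C)O2
F3 | step 3 | [(4R)-2,2-dimethyl-1,3-dioxolan-4-yl]{(2R,3S)-2-[(1E)-2-(TIPSOCH2)hexa-1,5-dien-1-yl]-2,3-dihydrofuran-3-yl}methanone | C1=C[C@@H]([C@H](O1)/C=C(/CO[Si](C(C)C)(C(C)C)C(C)C)CCC=C)C(=O)[C@H]2COC(C)(C)O2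
F4 | step 3 | (R)-[(4R)-2,2-dimethyl-1,3-dioxolan-4-yl]{(2R,3R)-2-[(1E)-2-(TIPSOCH2)hexa-1,5-dien-1-yl]-2,3-dihydrofuran-3-yl}methanol | C1=C[C@@H]([C@H](O1)/C=C(/CO[Si](C(C)C)(C(C)C)C(C)C)CCC=C)[C@@H](O)[C@H]2COC(C)(C)O2
F5 | step 8 | (R)-[(4R)-2,2-dimethyl-1,3-dioxolan-4-yl]{(2R,3S)-4-methylidene-5-oxo-2-[(1E,5E)-7-oxo-2-(TIPSOCH2)hepta-1,5-dien-1-yl]oxolan-3-yl}methyl (2R)-2-methylbutanoate | C=C1C(=O)O[C@H](/C=C(/CO[Si](C(C)C)(C(C)C)C(C)C)CC/C=C/C=O)[C@H]1[C@@H](OC(=O)[C@H](C)CC)[C@H]2COC(C)(C)O2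
F6 | step 8 | (R)-[(4R)-2,2-dimethyl-1,3-dioxolan-4-yl]{(2R,3S)-2-[(1E,5Z)-6-iodo-7-oxo-2-(TIPSOCH2)hepta-1,5-dien-1-yl]-4-methylidene-5-oxooxolan-3-yl}methyl (2R)-2-methylbutanoate | C=C1C(=O)O[C@H](/C=C(/CO[Si](C(C)C)(C(C)C)C(C)C)CC/C=C(/C=O)I)[C@H]1[C@@H](OC(=O)[C@H](C)CC)[C@H]2COC(C)(C)O2
F7 | step 8 | (R)-[(4R)-2,2-dimethyl-1,3-dioxolan-4-yl]{(2R,3S)-2-[(1E,5Z)-7,7-diethoxy-6-iodo-2-(TIPSOCH2)hepta-1,5-dien-1-yl]-4-methylidene-5-oxooxolan-3-yl}methyl (2R)-2-methylbutanoate | C=C1C(=O)O[C@H](/C=C(/CO[Si](C(C)C)(C(C)C)C(C)C)CC/C=C(/C(OCC)OCC)I)[C@H]1[C@@H](OC(=O)[C@H](C)CC)[C@H]2COC(C)(C)O2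
F8 | step 8 | (1R,2R)-1-{(2R,3S)-2-[(1E,5Z)-7,7-diethoxy-6-iodo-2-(TIPSOCH2)hepta-1,5-dien-1-yl]-4-methylidene-5-oxooxolan-3-yl}-2,3-dihydroxypropyl (2R)-2-methylbutanoate | C=C1C(=O)O[C@H](/C=C(/CO[Si](C(C)C)(C(C)C)C(C)C)CC/C=C(/C(OCC)OCC)I)[C@H]1[C@@H](OC(=O)[C@H](C)CC)[C@H](O)CO
F9 | step 8 | (1R)-1-{(2R,3S)-2-[(1E,5Z)-7,7-diethoxy-6-iodo-2-(TIPSOCH2)hepta-1,5-dien-1-yl]-4-methylidene-5-oxooxolan-3-yl}-2-oxoethyl (2R)-2-methylbutanoate | C=C1C(=O)O[C@H](/C=C(/CO[Si](C(C)C)(C(C)C)C(C)C)CC/C=C(/C(OCC)OCC)I)[C@H]1[C@@H](OC(=O)[C@H](C)CC)C=O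
F10 | step 8 | dichlorochromium alkenyl species derived from F9 (chromium in place of iodine) | C=C1C(=O)O[C@H](/C=C(/CO[Si](C(C)C)(C(C)C)C(C)C)CC/C=C(/C(OCC)OCC)[Cr](Cl)Cl)[C@H]1[C@@H](OC(=O)[C@H](C)CC)C=O
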